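## Retrosynthetic overview

1. Target 21 comes from the nonamethyl compound 19 by two deprotections: the two methyl esters with Me3SnOH, then the seven aryl methyl ethers with Me3SiI/quinoline. All four stereocentres are already present in 19.
2. Key disconnection: the C2–C3 bond of the 2,3-dihydrobenzofuran (ring O1–C2–C3–C3a–C7a). C3 carries the ester and sits on C3a, C2 is benzylic and sits on O1, so the bond is made from a diazoacetate carbon on C3a and the O–CH2 of a 3,4-dimethoxybenzyl ether on the C7a oxygen (diazo ester 17). This is the only ring formed in the route, and it is formed last.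
3. 17 comes from diazo transfer on arylacetate 16, which comes from esterifying the arylacetic acid 13 with methyl (R)-aryllactate 15 (from (R)-danshensu).
4. 13 comes from oxidative cleavage of the C-allyl group of 11. The caffeoyloxy ester chain comes from copper-catalysed opening of methyl (R)-glycidate by the aryl Grignard reagent of bromide 6, then acylation with 3,4-dimethoxycinnamic acid.
5. 6 comes from 5-bromo-2-methoxyphenol by O-allylation, Claisen rearrangement and 3,4-dimethoxybenzylation.

Key step: step 11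

Assumption: the facial sense of the phthaloyl-tert-leucinate dirhodium catalysts is taken from their behaviour with simple 2-(benzyloxy)aryl diazoacetates, which points to the (R)-configured catalyst Rh2(R-PTTL)4 for the (2S) centre; if the (R)-lactate ester reverses this sense, the enantiomeric catalyst is used with no other change.

## Route

Step 1
Reactants: 1 5-bromo-2-methoxyphenol; 2 allyl bromide
Product: 3 2-(allyloxy)-4-bromo-1-methoxybenzene
Conditions: K2CO3, DMF, 23 °C
Reagents that add atoms: none
Why: Williamson ether synthesis, SN2 attack of the phenoxide on the allylic bromide.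

Step 2
Reactants: 3 2-(allyloxy)-4-bromo-1-methoxybenzene
Product: 4 2-allyl-3-bromo-6-methoxyphenol
Conditions: N,N-diethylaniline, 195 °C, argon
Reagents that add atoms: none
Why: Aromatic Claisen rearrangement; the other ortho carbon carries the methoxy group, so the allyl group should go to the one free ortho position, between the oxygen and the bromine.

Step 3
Reactants: 4 2-allyl-3-bromo-6-methoxyphenol; 5 3,4-dimethoxybenzyl chloride
Product: 6 2-allyl-1-bromo-3-[(3,4-dimethoxybenzyl)oxy]-4-methoxybenzene
Conditions: K2CO3, DMF, 60 °C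
Reagents that add atoms: none
Why: Williamson ether synthesis; the electron-rich benzylic chloride is reactive enough to alkylate the flanked phenoxide.

Step 4
Reactants: 6 2-allyl-1-bromo-3-[(3,4-dimethoxybenzyl)oxy]-4-methoxybenzene; 7 methyl (R)-glycidate
Product: 9 methyl (2R)-3-{2-allyl-3-[(3,4-dimethoxybenzyl)oxy]-4-methoxyphenyl}-2-hydroxypropanoate, via arylmagnesium bromide 8 (not isolated)
Conditions: Mg turnings (I2-activated), THF, 45 °C; then CuBr·SMe2 (10 mol%), 7, THF, −40 → −20 °C; aq. NH4Cl
Reagents that add atoms: magnesium, [Mg] (held in 8 only, lost on work-up)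
Why: Grignard formation followed by copper-catalysed SN2 opening of the epoxide at its unsubstituted CH2, which at low temperature should be faster than attack on the ester; the glycidate stereocentre is not touched, so (R) is carried into the lactate.

Step 5
Reactants: 9 methyl (2R)-3-{2-allyl-3-[(3,4-dimethoxybenzyl)oxy]-4-methoxyphenyl}-2-hydroxypropanoate; 10 (E)-3,4-dimethoxycinnamic acid
Product: 11 methyl (2R)-3-{2-allyl-3-[(3,4-dimethoxybenzyl)oxy]-4-methoxyphenyl}-2-{[(E)-3-(3,4-dimethoxyphenyl)acryloyl]oxy}propanoate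
Conditions: DCC, DMAP (cat.), CH2Cl2, 0 → 23 °C
Reagents that add atoms: none
Why: Steglich esterification; the stereocentre is on the alcohol partner and takes no part in the bond formation.

Step 6
Reactants: 11 methyl (2R)-3-{2-allyl-3-[(3,4-dimethoxybenzyl)oxy]-4-methoxyphenyl}-2-{[(E)-3-(3,4-dimethoxyphenyl)acryloyl]oxy}propanoate
Product: 12 methyl (2R)-2-{[(E)-3-(3,4-dimethoxyphenyl)acryloyl]oxy}-3-{3-[(3,4-dimethoxybenzyl)oxy]-4-methoxy-2-(2-oxoethyl)phenyl}propanoate
Conditions: OsO4 (2 mol%), NaIO4, 2,6-lutidine, 1,4-dioxane/H2O, 0 → 23 °C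
Reagents that add atoms: osmium tetroxide, O=[Os](=O)(=O)=O; sodium periodate, [Na+].[O-]I(=O)(=O)=O
Why: Lemieux–Johnson oxidation; OsO4 should dihydroxylate the isolated terminal alkene faster than the ester-conjugated cinnamate alkene, and periodate cleaves the diol to the arylacetaldehyde.

Step 7
Reactants: 12 methyl (2R)-2-{[(E)-3-(3,4-dimethoxyphenyl)acryloyl]oxy}-3-{3-[(3,4-dimethoxybenzyl)oxy]-4-methoxy-2-(2-oxoethyl)phenyl}propanoate
Product: 13 {2-[(2R)-2-{[(E)-3-(3,4-dimethoxyphenyl)acryloyl]oxy}-3-methoxy-3-oxopropyl]-6-[(3,4-dimethoxybenzyl)oxy]-5-methoxyphenyl}acetic acid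
Conditions: NaClO2, NaH2PO4, 2-methyl-2-butene, t-BuOH/H2O, 0 → 23 °C
Reagents that add atoms: sodium chlorite, [Na+].[O-]Cl=O
Why: Pinnick oxidation; chlorous acid oxidises only the aldehyde, and the alkene scavenger removes hypochlorous acid before it can attack the electron-rich arenes or the cinnamate.

Step 8
Reactants: 14 sodium (R)-3-(3,4-dihydroxyphenyl)lactate
Product: 15 methyl (2R)-3-(3,4-dimethoxyphenyl)-2-hydroxypropanoate
Conditions: MeI (3.5 equiv), K2CO3, DMF, 23 °C, argon
Reagents that add atoms: iodomethane, CI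
Why: SN2 O-methylation of the carboxylate and the two phenoxides; carbonate does not deprotonate the secondary alcohol, and the stereocentre is not involved.

Step 9
Reactants: 13 {2-[(2R)-2-{[(E)-3-(3,4-dimethoxyphenyl)acryloyl]oxy}-3-methoxy-3-oxopropyl]-6-[(3,4-dimethoxybenzyl)oxy]-5-methoxyphenyl}acetic acid; 15 methyl (2R)-3-(3,4-dimethoxyphenyl)-2-hydroxypropanoate
Product: 16 (2R)-3-(3,4-dimethoxyphenyl)-1-methoxy-1-oxopropan-2-yl ester of acid 13
Conditions: DCC, DMAP (cat.), CH2Cl2, 0 → 23 °C
Reagents that add atoms: none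
Why: Steglich esterification of an arylacetic acid that has no stereocentre alpha to the activated carbonyl, so nothing can epimerise; the lactate centre of 15 is on the alcohol side.

Step 10
Reactants: 16 (2R)-3-(3,4-dimethoxyphenyl)-1-methoxy-1-oxopropan-2-yl ester of acid 13
Product: 17 seco diazo ester (alpha-diazo derivative of 16 at the arylacetate carbon)
Conditions: p-ABSA, DBU, MeCN, 0 → 23 °C
Reagents that add atoms: 4-acetamidobenzenesulfonyl azide (p-ABSA), CC(=O)Nc1ccc(cc1)S(=O)(=O)N=[N+]=[N-]
Why: Regitz diazo transfer; only the arylacetate CH2, benzylic and alpha to an ester, is acidic enough for DBU, so the two lactate centres should stay untouched.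

Step 11
Reactants: 17 seco diazo ester
Product: 19 nonamethyl derivative of the target (trans-2S,3S; seven aryl methyl ethers; two methyl esters), via cis-(2S,3R) insertion product 18 (not isolated)
Conditions: Rh2(R-PTTL)4 [dirhodium tetrakis(N-phthaloyl-(R)-tert-leucinate)] (2 mol%), toluene, 4 Å MS, −40 → 0 °C, slow addition of 17; then DBU (0.5 equiv), 23 °C
Reagents that add atoms: none
Why: The divalent rhodium carboxylate takes N2 from 17 to give a donor/acceptor carbenoid at C3, which pulls a hydride-like hydrogen from the O–CH2 of the 3,4-dimethoxybenzyl ether in a concerted, asynchronous three-centre transition state and so forms C2–C3. The closest known reaction is the enantioselective dirhodium-catalysed intramolecular C–H insertion of 2-(benzyloxy)aryl diazoacetates to cis-2-aryl-2,3-dihydrobenzofuran-3-carboxylates. The one ring (O1–C2–C3–C3a–C7a) closes as a 1,5 C–H insertion, the new bond joining the carbenoid carbon to the fifth atom of the chain. C2 is set by the chiral phthalimido-carboxylate pocket of the catalyst, which selects one of the two diastereotopic ether hydrogens; C3 should form cis under kinetic control and is then brought to the more stable trans (3S) arrangement by DBU equilibration of the one proton that is both benzylic and alpha to an ester, under the base that leaves the lactate centres alone in step 10. Site selectivity is needed against the tertiary lactate C–H of the C4 side chain (also 1,5-related), the lactate ester group, the cinnamate alkene and the arene rings; it is secured because the ether CH2 is both benzylic to an electron-rich arene and alpha to oxygen, whereas the competing C–H is deactivated by its ester and acyloxy groups and the alkene is remote and electron-poor. Any minor C2 epimer is a diastereomer because of the two lactate centres and should be removable by chromatography.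

Step 12
Reactants: 19 nonamethyl derivative of the target
Product: 20 heptamethyl ether diacid (both methyl esters of 19 cleaved to CO2H)
Conditions: Me3SnOH, 1,2-dichloroethane, 75 °C; then 5% aq. HCl
Reagents that add atoms: trimethyltin hydroxide, C[Sn](C)(C)O
Why: Trimethyltin hydroxide ester hydrolysis; it should cleave the unhindered, acyloxy-activated methyl esters and spare the two secondary alkyl esters, under near-neutral conditions that do not epimerise.

Step 13
Reactants: 20 heptamethyl ether diacid
Product: 21 target CNP0201431.1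
Conditions: Me3SiI (excess), quinoline, 130 °C, sealed tube, argon; then dilute aq. HCl, reverse-phase purification
Reagents that add atoms: none
Why: Silyl iodide cleavage of aryl methyl ethers (O-silylation, then SN2 of iodide on methyl); quinoline buffers the hydrogen iodide so that the two esters and the benzylic C2–O bond should survive, and the work-up hydrolyses the silyl ethers and silyl esters.

## Compound list

1 | 5-bromo-2-methoxyphenol | COc1ccc(Br)cc1O | starting material
2 | allyl bromide | C=CCBr | starting material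
3 | 2-(allyloxy)-4-bromo-1-methoxybenzene | COc1ccc(Br)cc1OCC=C | intermediate
4 | 2-allyl-3-bromo-6-methoxyphenol | COc1ccc(Br)c(CC=C)c1O | intermediate
5 | 3,4-dimethoxybenzyl chloride | COc1ccc(CCl)cc1OC | starting material
6 | 2-allyl-1-bromo-3-[(3,4-dimethoxybenzyl)oxy]-4-methoxybenzene | COc1ccc(Br)c(CC=C)c1OCc1ccc(OC)c(OC)c1 | intermediate
7 | methyl (R)-glycidate | COC(=O)[C@H]1CO1 | starting material
8 | {2-allyl-3-[(3,4-dimethoxybenzyl)oxy]-4-methoxyphenyl}magnesium bromide | COc1ccc([Mg]Br)c(CC=C)c1OCc1ccc(OC)c(OC)c1 | intermediate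
9 | methyl (2R)-3-{2-allyl-3-[(3,4-dimethoxybenzyl)oxy]-4-methoxyphenyl}-2-hydroxypropanoate | O[C@H](Cc1ccc(OC)c(OCc2ccc(OC)c(OC)c2)c1CC=C)C(=O)OC | intermediate
10 | (E)-3,4-dimethoxycinnamic acid | COc1ccc(/C=C/C(=O)O)cc1OC | starting material
11 | methyl (2R)-3-{2-allyl-3-[(3,4-dimethoxybenzyl)oxy]-4-methoxyphenyl}-2-{[(E)-3-(3,4-dimethoxyphenyl)acryloyl]oxy}propanoate | O=C(/C=C/c1ccc(OC)c(OC)c1)O[C@H](Cc1ccc(OC)c(OCc2ccc(OC)c(OC)c2)c1CC=C)C(=O)OC | intermediate
12 | methyl (2R)-2-{[(E)-3-(3,4-dimethoxyphenyl)acryloyl]oxy}-3-{3-[(3,4-dimethoxybenzyl)oxy]-4-methoxy-2-(2-oxoethyl)phenyl}propanoate | O=C(/C=C/c1ccc(OC)c(OC)c1)O[C@H](Cc1ccc(OC)c(OCc2ccc(OC)c(OC)c2)c1CC=O)C(=O)OC | intermediate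
13 | {2-[(2R)-2-{[(E)-3-(3,4-dimethoxyphenyl)acryloyl]oxy}-3-methoxy-3-oxopropyl]-6-[(3,4-dimethoxybenzyl)oxy]-5-methoxyphenyl}acetic acid | O=C(/C=C/c1ccc(OC)c(OC)c1)O[C@H](Cc1ccc(OC)c(OCc2ccc(OC)c(OC)c2)c1CC(=O)O)C(=O)OC | intermediate
14 | sodium (R)-3-(3,4-dihydroxyphenyl)lactate (danshensu sodium salt) | [Na+].O[C@H](Cc1ccc(O)c(O)c1)C([O-])=O | starting material
15 | methyl (2R)-3-(3,4-dimethoxyphenyl)-2-hydroxypropanoate | O[C@H](Cc1ccc(OC)c(OC)c1)C(=O)OC | intermediate
16 | (2R)-3-(3,4-dimethoxyphenyl)-1-methoxy-1-oxopropan-2-yl ester of acid 13 | O=C(/C=C/c1ccc(OC)c(OC)c1)O[C@H](Cc1ccc(OC)c(OCc2ccc(OC)c(OC)c2)c1CC(=O)O[C@H](Cc1ccc(OC)c(OC)c1)C(=O)OC)C(=O)OC | intermediate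
17 | seco diazo ester (aryldiazoacetate of 16) | O=C(/C=C/c1ccc(OC)c(OC)c1)O[C@H](Cc1ccc(OC)c(OCc2ccc(OC)c(OC)c2)c1C(=[N+]=[N-])C(=O)O[C@H](Cc1ccc(OC)c(OC)c1)C(=O)OC)C(=O)OC | intermediate
18 | cis-(2S,3R) insertion product (C3 epimer of 19) | O=C(/C=C/c1ccc(OC)c(OC)c1)O[C@H](Cc1ccc(OC)c2c1[C@@H](C(=O)O[C@H](Cc1ccc(OC)c(OC)c1)C(=O)OC)[C@@H](c1ccc(OC)c(OC)c1)O2)C(=O)OC | intermediate
19 | nonamethyl derivative of the target, trans-(2S,3S) | O=C(/C=C/c1ccc(OC)c(OC)c1)O[C@H](Cc1ccc(OC)c2c1[C@H](C(=O)O[C@H](Cc1ccc(OC)c(OC)c1)C(=O)OC)[C@@H](c1ccc(OC)c(OC)c1)O2)C(=O)OC | intermediate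
20 | heptamethyl ether diacid | O=C(/C=C/c1ccc(OC)c(OC)c1)O[C@H](Cc1ccc(OC)c2c1[C@H](C(=O)O[C@H](Cc1ccc(OC)c(OC)c1)C(=O)O)[C@@H](c1ccc(OC)c(OC)c1)O2)C(=O)O | intermediate
21 | CNP0201431.1, (2R)-2-{[(2S,3S)-4-[(2R)-2-carboxy-2-{[(E)-3-(3,4-dihydroxyphenyl)acryloyl]oxy}ethyl]-2-(3,4-dihydroxyphenyl)-7-hydroxy-2,3-dihydro-1-benzofuran-3-carbonyl]oxy}-3-(3,4-dihydroxyphenyl)propanoic acid | O=C(/C=C/c1ccc(O)c(O)c1)O[C@H](Cc1ccc(O)c2c1[C@H](C(=O)O[C@H](Cc1ccc(O)c(O)c1)C(=O)O)[C@@H](c1ccc(O)c(O)c1)O2)C(=O)O | target

## Step count and risks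

Total step count: 13. Longest linear sequence: 12 steps (steps 1–7 and 9–13, from 5-bromo-2-methoxyphenol); step 8 is a one-step side branch.

Steps most likely to fail:

**Step 11 (carbenoid C–H insertion).** What may go wrong is poor discrimination between the two diastereotopic ether hydrogens when the chiral lactate ester and the crowded, twice ortho-substituted carbenoid work against the catalyst, or diversion of the carbenoid towards the lactate ester group. The fallback sets out from acid 13 and closes the ring on an achiral, reductively cleavable ester; the lactate is then attached without activating the C3 acid. Acid 13 is esterified with 2,2,2-trichloroethanol (DCC, DMAP) to the trichloroethyl arylacetate F1. Diazo transfer (p-ABSA, DBU) gives the trichloroethyl aryldiazoacetate F2. Insertion and DBU equilibration under the conditions of step 11 give the trans-(2S,3S) dihydrobenzofuran trichloroethyl ester F3. Zn in AcOH/THF releases the trans C3 carboxylic acid F4. Methyl (2S)-3-(3,4-dimethoxyphenyl)-2-hydroxypropanoate F5 is made from 3,4-dimethoxyphenylmagnesium bromide and methyl (S)-glycidate under the conditions of step 4. A Mitsunobu esterification of F4 with F5 (PPh3, DIAD, THF) inverts the lactate carbon to (R); the carboxylate acts only as nucleophile, so C3 is not exposed to an activated acyl stage. The fallback comes back to the route at 19.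

**Step 13 (sevenfold ether cleavage).** What may go wrong is cleavage of the two secondary esters, opening of the benzylic C2–O bond at 130 °C, or incomplete demethylation. The fallback sets out from 19 and reverses the order of the two deprotections. The seven aryl methyl ethers are cleaved first on the neutral diester by a boron halide at low temperature (BBr3, CH2Cl2, −78 → 0 °C), giving the heptaphenol dimethyl ester F6. The two methyl esters are then hydrolysed with Me3SnOH (1,2-dichloroethane, 75 °C; acidic work-up under argon). The fallback comes back to the route at 21.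

**Step 6 (oxidative cleavage of the allyl group).** What may go wrong is competing dihydroxylation and cleavage of the cinnamate alkene. The fallback sets out from 9 and introduces the cinnamate only after the oxidation. Alcohol 9 is silylated (TBSCl, imidazole, DMF) to the silyl ether F7. Lemieux–Johnson oxidation gives the arylacetaldehyde F8, and Pinnick oxidation gives the arylacetic acid F9. Steglich esterification with 15 gives the arylacetate F10. HF·pyridine in THF removes the silyl group to give the hydroxy diester F11. Steglich acylation of F11 with 10 comes back to the route at 16.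

## Further compounds

F1 | step 11 | 2,2,2-trichloroethyl ester of acid 13 | O=C(/C=C/c1ccc(OC)c(OC)c1)O[C@H](Cc1ccc(OC)c(OCc2ccc(OC)c(OC)c2)c1CC(=O)OCC(Cl)(Cl)Cl)C(=O)OC
F2 | step 11 | 2,2,2-trichloroethyl aryldiazoacetate | O=C(/C=C/c1ccc(OC)c(OC)c1)O[C@H](Cc1ccc(OC)c(OCc2ccc(OC)c(OC)c2)c1C(=[N+]=[N-])C(=O)OCC(Cl)(Cl)Cl)C(=O)OC
F3 | step 11 | trans-(2S,3S) dihydrobenzofuran 2,2,2-trichloroethyl ester | O=C(/C=C/c1ccc(OC)c(OC)c1)O[C@H](Cc1ccc(OC)c2c1[C@H](C(=O)OCC(Cl)(Cl)Cl)[C@@H](c1ccc(OC)c(OC)c1)O2)C(=O)OC
F4 | step 11 | trans-(2S,3S) dihydrobenzofuran-3-carboxylic acid | O=C(/C=C/c1ccc(OC)c(OC)c1)O[C@H](Cc1ccc(OC)c2c1[C@H](C(=O)O)[C@@H](c1ccc(OC)c(OC)c1)O2)C(=O)OC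
F5 | step 11 | methyl (2S)-3-(3,4-dimethoxyphenyl)-2-hydroxypropanoate | O[C@@H](Cc1ccc(OC)c(OC)c1)C(=O)OC
F6 | step 13 | heptaphenol dimethyl ester | O=C(/C=C/c1ccc(O)c(O)c1)O[C@H](Cc1ccc(O)c2c1[C@H](C(=O)O[C@H](Cc1ccc(O)c(O)c1)C(=O)OC)[C@@H](c1ccc(O)c(O)c1)O2)C(=O)OC
F7 | step 6 | tert-butyldimethylsilyl ether of 9 | CC(C)(C)[Si](C)(C)O[C@H](Cc1ccc(OC)c(OCc2ccc(OC)c(OC)c2)c1CC=C)C(=O)OC
F8 | step 6 | silyl-protected arylacetaldehyde | CC(C)(C)[Si](C)(C)O[C@H](Cc1ccc(OC)c(OCc2ccc(OC)c(OC)c2)c1CC=O)C(=O)OC
F9 | step 6 | silyl-protected arylacetic acid | CC(C)(C)[Si](C)(C)O[C@H](Cc1ccc(OC)c(OCc2ccc(OC)c(OC)c2)c1CC(=O)O)C(=O)OC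
F10 | step 6 | silyl-protected arylacetate of 15 | CC(C)(C)[Si](C)(C)O[C@H](Cc1ccc(OC)c(OCc2ccc(OC)c(OC)c2)c1CC(=O)O[C@H](Cc1ccc(OC)c(OC)c1)C(=O)OC)C(=O)OC
F11 | step 6 | hydroxy diester | O[C@H](Cc1ccc(OC)c(OCc2ccc(OC)c(OC)c2)c1CC(=O)O[C@H](Cc1ccc(OC)c(OC)c1)C(=O)OC)C(=O)OC
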